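## Retrosynthetic overview

1. Target ⇐ O-desilylation and stereospecific anti-dehydration of an unlike γ-(α-hydroxyalkyl)butenolide. The E alkene (side chain cis to ring C–H) is the less stable isomer, so its geometry is encoded in two transient stereocentres.
2. Aldol adduct ⇐ direct vinylogous aldol (C20–C21 bond) between a 3-(silyloxymethyl)butenolide and the (R)-α-methyl C1–C20 aldehyde.
3. Aldehyde ⇐ oxidation of the alcohol from a B-alkyl Suzuki coupling (C13–C15 bond) of a (Z)-2-iodo-2-alkene (C1–C14) with (R)-2-methylpent-4-en-1-ol (C15–C20).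
4. (R)-2-Methylpent-4-en-1-ol ⇐ organo-SOMO α-allylation of propanal, which sets the only permanent stereocentre. Vinyl iodide ⇐ geranyl acetate by ozonolysis, Z-selective iodo-Wittig olefination and Cu-catalysed 3-furylmethyl Grignard coupling.
5. Rings: none is closed by cyclisation. The 3-substituted furan is bought in; the butenolide ring is made by oxidation of furan-3-ylmethanol and joined last.

Assumption: the SMILES is read literally, i.e. stereocentre R, C12=C13 Z, C7=C8 E, exocyclic C20=C21 E (chain trans to ring O); locants C1–C25 follow variabilin numbering.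
Assumption: 3-(chloromethyl)furan is bought (otherwise one step from furan-3-ylmethanol with SOCl2).

## Route

Step 1
Reactants: 1 propanal; 2 allyltrimethylsilane
Product: 4 (2R)-2-methylpent-4-en-1-ol, via (2R)-2-methylpent-4-enal 3 (not isolated)
Conditions: (2S,5S)-5-benzyl-2-tert-butyl-3-methylimidazolidin-4-one·TFA (20 mol%), CAN (2 equiv), NaHCO3, DME, −20 °C; then NaBH4, EtOH, 0 °C
Reagents that add atoms: none
Why: Organo-SOMO α-allylation: CAN oxidises the enamine to a radical cation whose Re face is shielded by the benzyl group, so the allylsilane adds to the Si face and gives the R centre (about 90% ee is typical for this reaction class; the sense is checked against the known alcohol), and in-flask NaBH4 reduction prevents racemisation and loss of the volatile aldehyde.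

Step 2
Reactants: 5 geranyl acetate
Product: 7 (2E)-3-methyl-6-oxohex-2-en-1-yl acetate, via secondary ozonide 6 (not isolated)
Conditions: O3 (1.0 equiv, Sudan Red end-point), CH2Cl2, −78 °C; then PPh3, −78 °C → rt
Reagents that add atoms: ozone, [O-][O+]=O
Why: Chemoselective ozonolysis: the electron-rich 6,7-alkene reacts much faster than the 2,3-alkene deactivated by the allylic acetate, whose E geometry is untouched.

Step 3
Reactants: 7 (2E)-3-methyl-6-oxohex-2-en-1-yl acetate; 8 ethyltriphenylphosphonium iodide
Product: 12 (2E,6Z)-7-iodo-3-methylocta-2,6-dien-1-yl acetate, via ethylidenetriphenylphosphorane 9 (not isolated), via (1-iodoethyl)triphenylphosphonium iodide 10 (not isolated), via (1-iodoethylidene)triphenylphosphorane 11 (not isolated)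
Conditions: 8, n-BuLi, THF, 0 °C; I2, −78 °C; NaHMDS, −20 °C; then 7, −78 → −20 °C
Reagents that add atoms: iodine, II
Why: Stork–Zhao-type Wittig olefination with the α-iodo ylide gives the (Z)-2-iodo-2-alkene (iodine cis to the chain) via the kinetically preferred cis-oxaphosphetane of an unstabilised ylide, typically ≥10:1 Z:E.

Step 4
Reactants: 12 (2E,6Z)-7-iodo-3-methylocta-2,6-dien-1-yl acetate; 13 3-(chloromethyl)furan
Product: 15 3-[(3E,7Z)-8-iodo-4-methylnona-3,7-dien-1-yl]furan, via (furan-3-ylmethyl)magnesium chloride 14 (not isolated)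
Conditions: 13, Mg, THF, 0 °C → rt; then 12, Li2CuCl4 (3 mol%), THF, −78 → 0 °C
Reagents that add atoms: none
Why: Copper-catalysed (Kochi-type) sp3–sp3 coupling of the Grignard reagent at the primary allylic acetate goes by α (SN2) substitution with retention of the E alkene, and the vinyl iodide is inert to Grignard/Cu at or below 0 °C.

Step 5
Reactants: 4 (2R)-2-methylpent-4-en-1-ol; 15 3-[(3E,7Z)-8-iodo-4-methylnona-3,7-dien-1-yl]furan
Product: 17 (2R,6Z,10E)-13-(furan-3-yl)-2,6,10-trimethyltrideca-6,10-dien-1-ol, via B-alkyl-9-BBN borinate 16 (not isolated)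
Conditions: 4, 9-BBN (2.2 equiv), THF, 0 °C → rt; then 15, Pd(dppf)Cl2 (5 mol%), AsPh3, Cs2CO3, DMF/H2O, rt
Reagents that add atoms: none
Why: 9-BBN hydroborates only the terminal alkene (the OH is tied up as a borinate) and the B-alkyl Suzuki–Miyaura coupling replaces iodine with retention, so the new chain is cis to the existing one (Z trisubstituted alkene) and the remote stereocentre is not involved.

Step 6
Reactants: 17 (2R,6Z,10E)-13-(furan-3-yl)-2,6,10-trimethyltrideca-6,10-dien-1-ol
Product: 18 (2R,6Z,10E)-13-(furan-3-yl)-2,6,10-trimethyltrideca-6,10-dienal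
Conditions: Dess–Martin periodinane, NaHCO3, CH2Cl2, 0 °C → rt
Reagents that add atoms: none
Why: Buffered Dess–Martin oxidation gives the α-methyl aldehyde without epimerisation and does not touch the furan or the trisubstituted alkenes.

Step 7
Reactants: 19 furan-3-ylmethanol
Product: 23 3-(hydroxymethyl)furan-2(5H)-one, via 2-lithio-3-(lithiooxymethyl)furan 20 (not isolated), via lithium furyltrimethoxyborate 21 (not isolated), via 3-(hydroxymethyl)furan-2-ol 22 (not isolated)
Conditions: n-BuLi (2.2 equiv), THF, −78 → 0 °C; B(OMe)3, −78 °C → rt; AcOH, then 30% H2O2, 0 °C → rt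
Reagents that add atoms: hydrogen peroxide, OO
Why: Alkoxide-directed ortho-lithiation occurs at C2, and borylation then oxidation of the C–B bond gives the 2-hydroxyfuran, which tautomerises to the conjugated butenolide.

Step 8
Reactants: 23 3-(hydroxymethyl)furan-2(5H)-one
Product: 24 3-({[tert-butyl(dimethyl)silyl]oxy}methyl)furan-2(5H)-one
Conditions: TBSCl, imidazole, CH2Cl2, 0 °C
Reagents that add atoms: tert-butyldimethylsilyl chloride, CC(C)(C)[Si](C)(C)Cl
Why: Standard silylation of the primary alcohol under mild imidazole conditions that do not open the lactone.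

Step 9
Reactants: 18 (2R,6Z,10E)-13-(furan-3-yl)-2,6,10-trimethyltrideca-6,10-dienal; 24 3-({[tert-butyl(dimethyl)silyl]oxy}methyl)furan-2(5H)-one
Product: 25 (5R)-3-({[tert-butyl(dimethyl)silyl]oxy}methyl)-5-[(1S,2R,6Z,10E)-13-(furan-3-yl)-1-hydroxy-2,6,10-trimethyltrideca-6,10-dien-1-yl]furan-2(5H)-one
Conditions: 24 (2 equiv), chiral bifunctional iminophosphorane–thiourea organocatalyst (10 mol%), PhMe, −60 °C; AcOH quench at −60 °C; chromatography
Reagents that add atoms: none
Why: Proposed new method: the bifunctional Brønsted-base/H-bond-donor catalyst deprotonates 24 at C5 to a catalyst-bound 2-furanolate, which attacks the thiourea-bound aldehyde through its γ-carbon in an open antiperiplanar transition state to give the unlike (5R,1'S; Felkin) adduct, whose relative configuration later encodes the E alkene (the 5S,1'R unlike isomer gives the same alkene); the C5 methylene of 24 should be deprotonated faster than the hindered α-CH of 18 at −60 °C, so C2' should not epimerise; closest known reaction type: amine–squaramide/thiourea- and guanidine-catalysed direct vinylogous aldol additions of γ-crotonolactone to aryl aldehydes (anti, i.e. unlike, selective), not yet shown for a 3-substituted butenolide with an α-stereogenic enolisable aliphatic aldehyde.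

Step 10
Reactants: 25 (5R)-3-({[tert-butyl(dimethyl)silyl]oxy}methyl)-5-[(1S,2R,6Z,10E)-13-(furan-3-yl)-1-hydroxy-2,6,10-trimethyltrideca-6,10-dien-1-yl]furan-2(5H)-one
Product: 27 (5E)-5-[(2R,6Z,10E)-13-(furan-3-yl)-2,6,10-trimethyltrideca-6,10-dien-1-ylidene]-3-(hydroxymethyl)furan-2(5H)-one, via TBS-protected E-ylidene butenolide 26 (not isolated)
Conditions: PPh3, DIAD, THF, 0 °C, dark; then HF·pyridine, pyridine, 0 °C
Reagents that add atoms: none
Why: Mitsunobu-type redox dehydration: the oxyphosphonium of the secondary alcohol loses the acidic γ-H by stereospecific anti-E2, which from the unlike (5R,1'S) adduct places the side chain cis to ring C4–H (E alkene), and buffered HF·pyridine then removes the primary TBS group without isomerising the alkene or touching the furan.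

## Compound list

1 | propanal | CCC=O | starting material
2 | allyltrimethylsilane | C=CC[Si](C)(C)C | starting material
3 | (2R)-2-methylpent-4-enal | C=CC[C@@H](C)C=O | intermediate (not isolated)
4 | (2R)-2-methylpent-4-en-1-ol | C=CC[C@@H](C)CO | intermediate
5 | geranyl acetate, (2E)-3,7-dimethylocta-2,6-dien-1-yl acetate | CC(C)=CCC/C(C)=C/COC(C)=O | starting material
6 | (2E)-5-(5,5-dimethyl-1,2,4-trioxolan-3-yl)-3-methylpent-2-en-1-yl acetate (secondary ozonide, either configuration at the ring CH) | CC(=O)OC/C=C(\C)CCC1OOC(C)(C)O1 | intermediate (not isolated)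
7 | (2E)-3-methyl-6-oxohex-2-en-1-yl acetate | O=CCC/C(C)=C/COC(C)=O | intermediate
8 | ethyltriphenylphosphonium iodide | CC[P+](c1ccccc1)(c1ccccc1)c1ccccc1.[I-] | starting material
9 | ethylidenetriphenylphosphorane | CC=P(c1ccccc1)(c1ccccc1)c1ccccc1 | intermediate (not isolated)
10 | (1-iodoethyl)triphenylphosphonium iodide | CC(I)[P+](c1ccccc1)(c1ccccc1)c1ccccc1.[I-] | intermediate (not isolated)
11 | (1-iodoethylidene)triphenylphosphorane | CC(I)=P(c1ccccc1)(c1ccccc1)c1ccccc1 | intermediate (not isolated)
12 | (2E,6Z)-7-iodo-3-methylocta-2,6-dien-1-yl acetate | C/C(I)=C/CC/C(C)=C/COC(C)=O | intermediate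
13 | 3-(chloromethyl)furan | ClCc1ccoc1 | starting material
14 | (furan-3-ylmethyl)magnesium chloride | Cl[Mg]Cc1ccoc1 | intermediate (not isolated)
15 | 3-[(3E,7Z)-8-iodo-4-methylnona-3,7-dien-1-yl]furan | C/C(I)=C/CC/C(C)=C/CCc1ccoc1 | intermediate
16 | 9-[(4R)-5-(9-borabicyclo[3.3.1]nonan-9-yloxy)-4-methylpentyl]-9-borabicyclo[3.3.1]nonane | B1(CCC[C@@H](C)COB2C3CCCC2CCC3)C2CCCC1CCC2 | intermediate (not isolated)
17 | (2R,6Z,10E)-13-(furan-3-yl)-2,6,10-trimethyltrideca-6,10-dien-1-ol | C/C(=C/CC/C(C)=C/CCc1ccoc1)CCC[C@@H](C)CO | intermediate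
18 | (2R,6Z,10E)-13-(furan-3-yl)-2,6,10-trimethyltrideca-6,10-dienal | C/C(=C/CC/C(C)=C/CCc1ccoc1)CCC[C@@H](C)C=O | intermediate
19 | furan-3-ylmethanol | OCc1ccoc1 | starting material
20 | 2-lithio-3-(lithiooxymethyl)furan | [Li]OCc1ccoc1[Li] | intermediate (not isolated)
21 | lithium [3-(lithiooxymethyl)furan-2-yl]trimethoxyborate | [Li+].[Li]OCc1ccoc1[B-](OC)(OC)OC | intermediate (not isolated)
22 | 3-(hydroxymethyl)furan-2-ol | OCc1ccoc1O | intermediate (not isolated)
23 | 3-(hydroxymethyl)furan-2(5H)-one | O=C1OCC=C1CO | intermediate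
24 | 3-({[tert-butyl(dimethyl)silyl]oxy}methyl)furan-2(5H)-one | CC(C)(C)[Si](C)(C)OCC1=CCOC1=O | intermediate
25 | (5R)-3-({[tert-butyl(dimethyl)silyl]oxy}methyl)-5-[(1S,2R,6Z,10E)-13-(furan-3-yl)-1-hydroxy-2,6,10-trimethyltrideca-6,10-dien-1-yl]furan-2(5H)-one | C/C(=C/CC/C(C)=C/CCc1ccoc1)CCC[C@@H](C)[C@H](O)[C@H]1C=C(CO[Si](C)(C)C(C)(C)C)C(=O)O1 | intermediate
26 | (5E)-3-({[tert-butyl(dimethyl)silyl]oxy}methyl)-5-[(2R,6Z,10E)-13-(furan-3-yl)-2,6,10-trimethyltrideca-6,10-dien-1-ylidene]furan-2(5H)-one | C/C(=C/CC/C(C)=C/CCc1ccoc1)CCC[C@@H](C)/C=C1\C=C(CO[Si](C)(C)C(C)(C)C)C(=O)O1 | intermediate (not isolated)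
27 | (5E)-5-[(2R,6Z,10E)-13-(furan-3-yl)-2,6,10-trimethyltrideca-6,10-dien-1-ylidene]-3-(hydroxymethyl)furan-2(5H)-one | C/C(=C/CC/C(C)=C/CCc1ccoc1)CCC[C@@H](C)/C=C1\C=C(CO)C(=O)O1 | target

## Step count and risks

Total steps: 10 (each flask counted once). Longest linear sequence: 7 (steps 2, 3, 4, 5, 6, 9, 10, from geranyl acetate).

Three steps most likely to fail:

Step 9 (the proposed new step). The aliphatic aldehyde may react slowly, the unlike:like ratio may be modest, and base-mediated epimerisation at C2 of 18 or retro-aldol may intervene. The fallback uses known chemistry and a different nucleophile and activation mode. It sets out from 24 and 18. Butenolide 24 is silylated with TMSOTf/Et3N to tert-butyl(dimethyl){[2-(trimethylsilyloxy)furan-3-yl]methoxy}silane F1. F1 and 18 are then joined in a fluoride-triggered vinylogous Mukaiyama aldol (TBAF 5 mol%, THF, −78 °C), a mode known to favour the unlike (erythro) adduct, with a citric acid/MeOH work-up to cleave the TMS ether. It comes back at 25 after chromatographic removal of the like isomers.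

Step 10. The anti-elimination may leak through an E1cB path to the more stable Z alkene, and the E alkene can isomerise under light, phosphine or acid. Any Z isomer is removed on AgNO3-impregnated silica.

Step 3. The iodo-Wittig olefination usually gives only 40–60% yield and some E isomer. The fallback builds the Z-haloalkene by cross-coupling instead of olefination. It sets out from 7. Ramirez dibromo-olefination (CBr4, PPh3, CH2Cl2, 0 °C) gives (2E)-7,7-dibromo-3-methylhepta-2,6-dien-1-yl acetate F2. Cu-catalysed coupling with Grignard reagent 14 as in step 4 gives 3-[(3E)-8,8-dibromo-4-methylocta-3,7-dien-1-yl]furan F3. Negishi trans-selective monomethylation (MeZnCl, Pd(DPEphos)Cl2, THF, 0 °C → rt) gives 3-[(3E,7Z)-8-bromo-4-methylnona-3,7-dien-1-yl]furan F4, the bromo analogue of 15. F4 is coupled with borane 16 under the conditions of step 5 (Pd(t-Bu3P)2 if the bromide is sluggish). It comes back at 17.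

Further compounds
F1 | step 9 | tert-butyl(dimethyl){[2-(trimethylsilyloxy)furan-3-yl]methoxy}silane | C[Si](C)(C)Oc1occc1CO[Si](C)(C)C(C)(C)C
F2 | step 3 | (2E)-7,7-dibromo-3-methylhepta-2,6-dien-1-yl acetate | BrC(Br)=CCC/C(C)=C/COC(C)=O
F3 | step 3 | 3-[(3E)-8,8-dibromo-4-methylocta-3,7-dien-1-yl]furan | BrC(Br)=CCC/C(C)=C/CCc1ccoc1
F4 | step 3 | 3-[(3E,7Z)-8-bromo-4-methylnona-3,7-dien-1-yl]furan | C/C(Br)=C/CC/C(C)=C/CCc1ccoc1
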